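**Retrosynthetic overview**

- 31 ⇐ 29: acid turns the 1,2-epoxy-3-ketone into the C1=C2(OH)–C3=O diosphenol and frees the acid. 29 ⇐ 25 (epoxidation, C4 methylenation) ⇐ 24 (allylic oxidation at C3) ⇐ 19 (C1 ketone to Δ1 alkene; C7 enol ether to ketone to inverted acetate).
- The strategy rests on the cis-fused decalin: ring A (C1–C5, C10) and ring B (C5–C10), with the contiguous centres C5 (quaternary, C-19), C10, C9 (quaternary, C-20 and the C11–C15 chain) and C8 (C-17), and oxygen at C7.
- 19 ⇐ 18: one intramolecular [4+2] of the diene C5=C6–C7(OSi)=C8 with the enone C9=C10–C1(=O), tethered through C1–C4. It forms C5–C10 and C8–C9, and rings A and B close together; no ring is made before or after.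
- 18 ⇐ acid half 7 (hexane-2,5-dione + two phosphonoacetates) + diene half 15 (5-chloropent-1-yne, AlMe3, propanoyl Weinreb amide), joined by Pd-catalysed acylation of an alkylzinc.

Key step: step 10

**Remarks on the chemistry (assumptions)**

- Clerodane numbering is used; β is the face of ring B carrying C-19 and H-10, α the face carrying C-17 and C-20. The target is then the 7β-acetate.
- The (S)-oxazaborolidinium catalyst is assumed to expose the enone face that leads to 19; this sense must be confirmed, and the (R)-catalyst gives the mirror-image series.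
- Conjugate bases formed by simple deprotonation (enolates, phosphonate anion) are not numbered. The oxirane face in 26–30 (drawn β) and C4 in 27/28 (left open) are inconsequential, since these centres are erased later.

**Route**

Step 1
Reactants: 1 hexane-2,5-dione; 2 trimethyl phosphonoacetate (2.3 equiv)
Product: 4 dimethyl (2E,6E)-3,6-dimethylocta-2,6-dienedioate, via keto enoate 3 (not isolated)
Conditions: NaH, THF, 0 °C to reflux; E,E isomer separated by chromatography/crystallisation
Reagents that add atoms: none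
Why: Double Horner–Wadsworth–Emmons olefination of the two methyl ketones by the preformed, weakly basic phosphonate anion should favour the E,E diester, with Z-containing isomers removed at this stage.

Step 2
Reactants: 4 dimethyl (2E,6E)-3,6-dimethylocta-2,6-dienedioate
Product: 5 (2E,6E)-8-methoxy-3,6-dimethyl-8-oxoocta-2,6-dienoic acid
Conditions: NaOH (1.0 equiv), THF–H2O, 0 °C; then HCl
Reagents that add atoms: sodium hydroxide [Na+].[OH-]
Why: Mono-saponification of a symmetric diester with one equivalent of hydroxide at low temperature should give mainly the half-ester, which is separated from diester and diacid by acid–base extraction (both recyclable).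

Step 3
Reactants: 5 (2E,6E)-8-methoxy-3,6-dimethyl-8-oxoocta-2,6-dienoic acid
Product: 6 1-tert-butyl 8-methyl (2E,6E)-3,6-dimethylocta-2,6-dienedioate
Conditions: t-BuOC(=NH)CCl3, BF3·OEt2 (cat.), CH2Cl2–cyclohexane, rt
Reagents that add atoms: tert-butyl 2,2,2-trichloroacetimidate CC(C)(C)OC(=N)C(Cl)(Cl)Cl
Why: Acid-catalysed imidate esterification transfers a tert-butyl cation to the carboxylic acid without touching the enoates, so the acid terminus can be released at the very end without hydrolysing the C7 acetate.

Step 4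
Reactants: 6 1-tert-butyl 8-methyl (2E,6E)-3,6-dimethylocta-2,6-dienedioate
Product: 7 (2E,6E)-8-tert-butoxy-3,6-dimethyl-8-oxoocta-2,6-dienoic acid
Conditions: LiOH·H2O, THF–MeOH–H2O, rt; then 1 M HCl to pH 3, 0 °C
Reagents that add atoms: lithium hydroxide [Li+].[OH-]
Why: Saponification is selective for the methyl ester because the hindered tert-butyl enoate resists hydroxide attack.

Step 5
Reactants: 8 5-chloropent-1-yne
Product: 10 (E)-5-chloro-1-iodo-2-methylpent-1-ene, via alkenylalane 9 (not isolated)
Conditions: AlMe3, Cp2ZrCl2 (20 mol%), CH2Cl2, 0 °C to rt; then I2, THF, −30 to 0 °C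
Reagents that add atoms: trimethylaluminium C[Al](C)C; iodine II
Why: Zirconium-catalysed carboalumination (Negishi carboalumination) adds Me–Al syn across the terminal alkyne, and iodinolysis with retention fixes the E trisubstituted alkene that becomes C5=C6.

Step 6
Reactants: 10 (E)-5-chloro-1-iodo-2-methylpent-1-ene; 11 N-methoxy-N-methylpropanamide
Product: 13 (E)-8-chloro-5-methyloct-4-en-3-one, via vinyllithium 12 (not isolated)
Conditions: t-BuLi (2 equiv), Et2O, −78 °C; then 11, −78 to 0 °C; aq. NH4Cl
Reagents that add atoms: none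
Why: Iodine–lithium exchange proceeds with retention of alkene geometry and the Weinreb amide acylation stops at the ketone through its chelated adduct; the amide is added at −78 °C before the vinyllithium can cyclise onto the alkyl chloride.

Step 7
Reactants: 13 (E)-8-chloro-5-methyloct-4-en-3-one
Product: 14 (E)-8-iodo-5-methyloct-4-en-3-one
Conditions: NaI, acetone, reflux
Reagents that add atoms: sodium iodide [Na+].[I-]
Why: Finkelstein exchange of the primary chloride, driven by precipitation of NaCl, supplies the iodide needed for zinc insertion.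

Step 8
Reactants: 14 (E)-8-iodo-5-methyloct-4-en-3-one
Product: 15 (2Z,4E)-8-iodo-5-methyl-3-(triisopropylsilyloxy)octa-2,4-diene
Conditions: KHMDS, THF, −78 °C; then TIPSOTf, −78 to 0 °C; Et3N-deactivated silica
Reagents that add atoms: triisopropylsilyl trifluoromethanesulfonate CC(C)[Si](C(C)C)(C(C)C)OS(=O)(=O)C(F)(F)F
Why: Kinetic α′-deprotonation of the enone at the ethyl CH2 with a silazide base and O-silylation should give the cross-conjugated 2-silyloxy diene mainly as the Z enol ether (C-17 cis to O), the alkenyl group acting like an aryl group in favouring the Z enolate.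

Step 9
Reactants: 15 (2Z,4E)-8-iodo-5-methyl-3-(triisopropylsilyloxy)octa-2,4-diene; 7 (2E,6E)-8-tert-butoxy-3,6-dimethyl-8-oxoocta-2,6-dienoic acid
Product: 18 tert-butyl (2E,6E,12E,14Z)-3,6,12-trimethyl-8-oxo-14-(triisopropylsilyloxy)hexadeca-2,6,12,14-tetraenoate, via alkylzinc iodide 16 (not isolated), via acid chloride 17 (not isolated)
Conditions: 15: Zn dust (TMSCl/BrCH2CH2Br-activated), THF, 40 °C; 7: 1-chloro-N,N,2-trimethylprop-1-en-1-amine, CH2Cl2, 0 °C to rt; then combine, Pd(PPh3)4 (5 mol%), THF, 0 °C to rt
Reagents that add atoms: none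
Why: Negishi acylation of a primary alkylzinc iodide with an enoyl chloride made under neutral conditions (no HCl, no E/Z scrambling, tert-butyl ester intact) gives the C1 ketone directly and tolerates the silyl dienol ether and both enoates.

Step 10
Reactants: 18 tert-butyl (2E,6E,12E,14Z)-3,6,12-trimethyl-8-oxo-14-(triisopropylsilyloxy)hexadeca-2,6,12,14-tetraenoate
Product: 19 tert-butyl 1-oxo-7-(triisopropylsilyloxy)-5β,10β-cis-cleroda-6,13E-dien-15-oate
Conditions: (S)-2-(o-tolyl)-diphenylprolinol oxazaborolidine (20 mol%), Tf2NH (16 mol%), CH2Cl2, −78 to −20 °C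
Reagents that add atoms: none
Why: Intramolecular Diels–Alder reaction catalysed by a chiral cationic boron Lewis acid (closest known type: oxazaborolidinium-catalysed [4+2] of enones with 2-silyloxy dienes, and catalysed cyclisations of 1,7,9-decatrien-3-ones), in which the catalyst binds the C1 carbonyl and the silyloxy diene adds in a concerted, asynchronous cycloaddition with the nucleophilic C8 bonding to the enone β-carbon C9 ahead of C5–C10. Ring B (C5–C10) closes as the six-membered cycloadduct ring and ring A (C1–C5, C10) closes in the same event as the C1–C4 tether bridges C10 and C5, through a transition state with the tether carbonyl endo (under the diene). C9 is set by the E enone (C-20 cis to C1), C5 and C8 by the diene geometry (tether and C-17 outside, C-19 and H-8 inside, so C-17 ends cis to C4 and trans to C-19), C10 and the cis fusion by the endo mode, and the absolute configuration of all four by the catalyst shielding one face of the bound enone. The step needs endo over exo selectivity and enone-face selectivity; the short four-atom tether carrying the activated carbonyl should secure the first, and two-point binding of the enone (B–O coordination plus the C10–H contact) the second. Regiochemistry is fixed by the tether and is also the electronically matched one, and any E silyl enol ether cannot cyclise because both inside positions of its diene would be occupied.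

Step 11
Reactants: 19 tert-butyl 1-oxo-7-(triisopropylsilyloxy)-5β,10β-cis-cleroda-6,13E-dien-15-oate
Product: 20 tert-butyl 1-(trifluoromethylsulfonyloxy)-7-(triisopropylsilyloxy)-cis-cleroda-1,6,13E-trien-15-oate
Conditions: KHMDS, THF, −78 °C; then PhNTf2, −78 to 0 °C
Reagents that add atoms: N-phenylbis(trifluoromethanesulfonimide) FC(F)(F)S(=O)(=O)N(c1ccccc1)S(=O)(=O)C(F)(F)F
Why: Kinetic enolisation occurs at the open C2 methylene and not at the shielded C10 methine (so the ring fusion is not epimerised), and O-triflation of the enolate gives the Δ1 enol triflate with the silyl enol ether and tert-butyl enoate untouched.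

Step 12
Reactants: 20 tert-butyl 1-(trifluoromethylsulfonyloxy)-7-(triisopropylsilyloxy)-cis-cleroda-1,6,13E-trien-15-oate
Product: 21 tert-butyl 7-(triisopropylsilyloxy)-cis-cleroda-1,6,13E-trien-15-oate
Conditions: Pd(OAc)2 (5 mol%), PPh3, Bu3N, HCO2H, DMF, 60 °C
Reagents that add atoms: none
Why: Palladium-catalysed formate reduction of the enol triflate (oxidative addition, formate decarboxylation, C–H reductive elimination) removes the C1 oxygen and leaves the C1=C2 alkene regiospecifically under buffered conditions that the silyl enol ether tolerates.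

Step 13
Reactants: 21 tert-butyl 7-(triisopropylsilyloxy)-cis-cleroda-1,6,13E-trien-15-oate
Product: 22 tert-butyl 7-oxo-cis-cleroda-1,13E-dien-15-oate
Conditions: TBAF, AcOH, THF, 0 °C
Reagents that add atoms: none
Why: Buffered fluoride desilylation releases the C7 ketone by protonation at C6 without basic epimerisation at C8, whose equatorial C-17 methyl is in any case the more stable arrangement.

Step 14
Reactants: 22 tert-butyl 7-oxo-cis-cleroda-1,13E-dien-15-oate
Product: 23 tert-butyl 7α-hydroxy-cis-cleroda-1,13E-dien-15-oate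
Conditions: NaBH4, MeOH, 0 °C
Reagents that add atoms: none
Why: In the ring-B chair the α face of the C7 carbonyl is blocked by two syn-axial carbons (C4 at C5 and C-20 at C9), so borohydride reduction should occur from the β face and give the axial 7α-alcohol (OH cis to C-17 and C-20); the enoate and isolated alkene are inert.

Step 15
Reactants: 23 tert-butyl 7α-hydroxy-cis-cleroda-1,13E-dien-15-oate
Product: 24 tert-butyl 7β-acetoxy-cis-cleroda-1,13E-dien-15-oate
Conditions: PPh3, DIAD, AcOH, toluene, 0 °C to rt
Reagents that add atoms: acetic acid CC(=O)O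
Why: Mitsunobu esterification displaces the axial oxyphosphonium by acetate from the open β face with inversion, installing the equatorial 7β-acetate of the target (trans to C-17, cis to C-19), the only face from which C7 can be reached.

Step 16
Reactants: 24 tert-butyl 7β-acetoxy-cis-cleroda-1,13E-dien-15-oate
Product: 25 tert-butyl 7β-acetoxy-3-oxo-cis-cleroda-1,13E-dien-15-oate
Conditions: Rh2(cap)4 (1 mol%), t-BuOOH (decane), K2CO3, CH2Cl2, rt
Reagents that add atoms: tert-butyl hydroperoxide CC(C)(C)OO
Why: Radical allylic C–H oxidation should select the C3 methylene, because the other allylic hydrogen (C10–H) lies near the alkene plane between two quaternary carbons and the allylic positions of the electron-poor side-chain enoate react more slowly, giving the Δ1-3-enone.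

Step 17
Reactants: 25 tert-butyl 7β-acetoxy-3-oxo-cis-cleroda-1,13E-dien-15-oate
Product: 26 tert-butyl 7β-acetoxy-1β,2β-epoxy-3-oxo-cis-cleroda-13E-en-15-oate
Conditions: t-BuOOH (decane), DBU, CH2Cl2, rt
Reagents that add atoms: tert-butyl hydroperoxide CC(C)(C)OO
Why: Weitz–Scheffer nucleophilic epoxidation under non-hydrolytic conditions attacks only the ring enone (the β,β-disubstituted tert-butyl enoate is not an acceptor and the acetate is not cleaved), expected anti to the pseudo-axial C10–C9 bond.

Step 18
Reactants: 26 tert-butyl 7β-acetoxy-1β,2β-epoxy-3-oxo-cis-cleroda-13E-en-15-oate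
Product: 29 tert-butyl 7β-acetoxy-1β,2β-epoxy-3-oxo-cis-cleroda-4(18),13E-dien-15-oate, via Mannich base 27 (not isolated), via methiodide 28 (not isolated)
Conditions: LiHMDS (1.05 equiv), THF, −78 °C; CH2=NMe2+ I−, −78 to 0 °C; then MeI, CH2Cl2, rt; then DBU, 0 °C
Reagents that add atoms: dimethyl(methylidene)ammonium iodide C=[N+](C)C.[I-]
Why: C4 is the only enolisable position of the epoxy ketone and the ketone is far more acidic than the acetate or enoate, so Mannich aminomethylation of the lithium enolate followed by quaternisation and E1cB (Hofmann-type) elimination places the exocyclic C4=C18 methylene without regiochemical ambiguity.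

Step 19
Reactants: 29 tert-butyl 7β-acetoxy-1β,2β-epoxy-3-oxo-cis-cleroda-4(18),13E-dien-15-oate
Product: 31 7β-acetoxy-2-hydroxy-3-oxo-5β,10β-cis-cleroda-1,4(18),13E-trien-15-oic acid (CNP0192653.1), via epoxy acid 30 (not isolated)
Conditions: TFA–H2O (9:1), 0 °C to rt
Reagents that add atoms: none
Why: Acidolysis cleaves the tert-butyl ester and the same acid isomerises the α,β-epoxy ketone to the diosphenol (acid-catalysed epoxy ketone to 2-hydroxy enone rearrangement: oxirane opening at C1 remote from the carbonyl, then β-elimination through the C2 enol); with C4 blocked by the methylene only the C1=C2(OH)–C3=O tautomer can form, and the acetate survives.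

**Compound list**

1 | hexane-2,5-dione | CC(=O)CCC(C)=O | starting material
2 | trimethyl phosphonoacetate | COC(=O)CP(=O)(OC)OC | starting material
3 | methyl (2E)-3-methyl-6-oxohept-2-enoate (mono-olefination product) | COC(=O)/C=C(C)/CCC(C)=O | intermediate (not isolated)
4 | dimethyl (2E,6E)-3,6-dimethylocta-2,6-dienedioate | COC(=O)/C=C(C)/CC/C(C)=C/C(=O)OC | intermediate
5 | (2E,6E)-8-methoxy-3,6-dimethyl-8-oxoocta-2,6-dienoic acid | COC(=O)/C=C(C)/CC/C(C)=C/C(=O)O | intermediate
6 | 1-tert-butyl 8-methyl (2E,6E)-3,6-dimethylocta-2,6-dienedioate | COC(=O)/C=C(C)/CC/C(C)=C/C(=O)OC(C)(C)C | intermediate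
7 | (2E,6E)-8-tert-butoxy-3,6-dimethyl-8-oxoocta-2,6-dienoic acid (acid half, C1/C9–C15) | CC(C)(C)OC(=O)/C=C(C)/CC/C(C)=C/C(=O)O | intermediate
8 | 5-chloropent-1-yne | C#CCCCCl | starting material
9 | (E)-(5-chloro-2-methylpent-1-enyl)dimethylalane | ClCCC/C(C)=C/[Al](C)C | intermediate (not isolated)
10 | (E)-5-chloro-1-iodo-2-methylpent-1-ene | ClCCC/C(C)=C/I | intermediate
11 | N-methoxy-N-methylpropanamide | CCC(=O)N(C)OC | starting material
12 | (E)-(5-chloro-2-methylpent-1-enyl)lithium | ClCCC/C(C)=C/[Li] | intermediate (not isolated)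
13 | (E)-8-chloro-5-methyloct-4-en-3-one | CCC(=O)/C=C(C)/CCCCl | intermediate
14 | (E)-8-iodo-5-methyloct-4-en-3-one | CCC(=O)/C=C(C)/CCCI | intermediate
15 | (2Z,4E)-8-iodo-5-methyl-3-(triisopropylsilyloxy)octa-2,4-diene (diene half, C2–C8) | ICCC/C(C)=C/C(O[Si](C(C)C)(C(C)C)C(C)C)=C/C | intermediate
16 | alkylzinc iodide of 15 | I[Zn]CCC/C(C)=C/C(O[Si](C(C)C)(C(C)C)C(C)C)=C/C | intermediate (not isolated)
17 | acid chloride of 7 | CC(C)(C)OC(=O)/C=C(C)/CC/C(C)=C/C(Cl)=O | intermediate (not isolated)
18 | tert-butyl (2E,6E,12E,14Z)-3,6,12-trimethyl-8-oxo-14-(triisopropylsilyloxy)hexadeca-2,6,12,14-tetraenoate (trienone; C9=C10 E, C5=C6 E, C7=C8 Z) | CC(C)(C)OC(=O)/C=C(C)/CC/C(C)=C/C(=O)CCC/C(C)=C/C(O[Si](C(C)C)(C(C)C)C(C)C)=C/C | intermediate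
19 | cis-fused octalone: tert-butyl 1-oxo-7-(triisopropylsilyloxy)-5β,10β-cis-cleroda-6,13E-dien-15-oate (C-19 and H-10 β; C-17 and C-20 α) | C1CCC(=O)[C@@H]2[C@@](C)(CC/C(C)=C/C(=O)OC(C)(C)C)[C@H](C)C(O[Si](C(C)C)(C(C)C)C(C)C)=C[C@]12C | intermediate
20 | C1 enol triflate of 19 (Δ1) | C1CC=C(OS(=O)(=O)C(F)(F)F)[C@@H]2[C@@](C)(CC/C(C)=C/C(=O)OC(C)(C)C)[C@H](C)C(O[Si](C(C)C)(C(C)C)C(C)C)=C[C@]12C | intermediate
21 | tert-butyl 7-(triisopropylsilyloxy)-cis-cleroda-1,6,13E-trien-15-oate | C1CC=C[C@@H]2[C@@](C)(CC/C(C)=C/C(=O)OC(C)(C)C)[C@H](C)C(O[Si](C(C)C)(C(C)C)C(C)C)=C[C@]12C | intermediate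
22 | tert-butyl 7-oxo-cis-cleroda-1,13E-dien-15-oate | C1CC=C[C@@H]2[C@@](C)(CC/C(C)=C/C(=O)OC(C)(C)C)[C@H](C)C(=O)C[C@]12C | intermediate
23 | tert-butyl 7α-hydroxy-cis-cleroda-1,13E-dien-15-oate (axial OH, cis to C-17/C-20) | C1CC=C[C@@H]2[C@@](C)(CC/C(C)=C/C(=O)OC(C)(C)C)[C@H](C)[C@H](O)C[C@]12C | intermediate
24 | tert-butyl 7β-acetoxy-cis-cleroda-1,13E-dien-15-oate (equatorial OAc, trans to C-17) | C1CC=C[C@@H]2[C@@](C)(CC/C(C)=C/C(=O)OC(C)(C)C)[C@H](C)[C@@H](OC(C)=O)C[C@]12C | intermediate
25 | tert-butyl 7β-acetoxy-3-oxo-cis-cleroda-1,13E-dien-15-oate | C1C(=O)C=C[C@@H]2[C@@](C)(CC/C(C)=C/C(=O)OC(C)(C)C)[C@H](C)[C@@H](OC(C)=O)C[C@]12C | intermediate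
26 | tert-butyl 7β-acetoxy-1β,2β-epoxy-3-oxo-cis-cleroda-13E-en-15-oate (oxirane drawn on the face of H-10) | C1C(=O)[C@H]3O[C@H]3[C@@H]2[C@@](C)(CC/C(C)=C/C(=O)OC(C)(C)C)[C@H](C)[C@@H](OC(C)=O)C[C@]12C | intermediate
27 | 18-(dimethylamino) Mannich base of 26 (C4 epimers) | CN(C)CC1C(=O)[C@H]3O[C@H]3[C@@H]2[C@@](C)(CC/C(C)=C/C(=O)OC(C)(C)C)[C@H](C)[C@@H](OC(C)=O)C[C@]12C | intermediate (not isolated)
28 | 18-(trimethylammonio) iodide of 27 (C4 epimers) | C[N+](C)(C)CC1C(=O)[C@H]3O[C@H]3[C@@H]2[C@@](C)(CC/C(C)=C/C(=O)OC(C)(C)C)[C@H](C)[C@@H](OC(C)=O)C[C@]12C.[I-] | intermediate (not isolated)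
29 | tert-butyl 7β-acetoxy-1β,2β-epoxy-3-oxo-cis-cleroda-4(18),13E-dien-15-oate | C=C1C(=O)[C@H]3O[C@H]3[C@@H]2[C@@](C)(CC/C(C)=C/C(=O)OC(C)(C)C)[C@H](C)[C@@H](OC(C)=O)C[C@]12C | intermediate
30 | 7β-acetoxy-1β,2β-epoxy-3-oxo-cis-cleroda-4(18),13E-dien-15-oic acid | C=C1C(=O)[C@H]3O[C@H]3[C@@H]2[C@@](C)(CC/C(C)=C/C(=O)O)[C@H](C)[C@@H](OC(C)=O)C[C@]12C | intermediate (not isolated)
31 | CNP0192653.1: 7β-acetoxy-2-hydroxy-3-oxo-5β,10β-cis-cleroda-1,4(18),13E-trien-15-oic acid | C=C1C(=O)C(O)=C[C@@H]2[C@@](C)(CC/C(C)=C/C(=O)O)[C@H](C)[C@@H](OC(C)=O)C[C@]12C | target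

**Step count**

Total: 19 steps. Longest linear sequence: 15 steps (steps 5–8, 9, 10–19 from 5-chloropent-1-yne; equally steps 1–4, 9, 10–19 from hexane-2,5-dione).

**Steps most likely to fail, with fallbacks**

Step 10 (key cycloaddition). The hindered β,β-disubstituted enone and the diene with an inside methyl may turn over too slowly at the temperatures where the chiral catalyst is selective. Facial selectivity may also be poor, or the dienol ether may be protodesilylated by free Tf2NH. The fallback sets out from 18 and returns at 19. The cyclisation is run without enantiocontrol, promoted by Me2AlCl (CH2Cl2, −78 to 0 °C) or thermally in toluene with BHT, which should give 19 together with its mirror image, ent-octalone F1. The two are then separated by preparative chromatography on a chiral stationary phase, and 19 re-enters at step 11.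

Step 15 (Mitsunobu inversion at C7). E2 elimination of the axial oxyphosphonium towards C6 or C8 may outrun substitution, or activation of the hindered alcohol may stall. The fallback sets out from ketone 22 and returns at 24, bypassing step 14. Single-electron reduction with SmI2 (THF, i-PrOH, −78 to 0 °C) runs under thermodynamic control through the ketyl and carbanion, not through hydride approach, and should give the equatorial alcohol, tert-butyl 7β-hydroxy-cis-cleroda-1,13E-dien-15-oate F2. Acetylation (Ac2O, pyridine, DMAP) then gives 24.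

Step 19 (epoxy ketone to diosphenol with ester cleavage). The protonated oxirane may follow an acyl-shift (ring-contraction) path, stop at the diol stage, or the exocyclic enone may add the acid. The fallback builds the diosphenol by α-ketol oxidation; it sets out from enone 25 and returns at 31.
- Conjugate reduction of 25 with L-Selectride (THF, −78 °C) gives the C2=C3 enolate regiospecifically; oxidation in the same flask with 2-(phenylsulfonyl)-3-phenyloxaziridine gives the 2-hydroxy-3-ketone F3.
- Silylation (TESCl, imidazole) gives the 2-triethylsilyloxy ketone F4.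
- Methylenation as in step 18 passes through the Mannich base F5 and its methiodide F6 to the 4(18)-methylene ketone F7.
- TFA–H2O removes the silyl ether and the tert-butyl ester to give the ketol acid F8.
- Oxidation of the α-ketol with Dess–Martin periodinane gives the 2,3-dione, which can enolise only towards C1, that is 31.

**Further compounds**

F1 | step 10 | ent-19, mirror image of the cis-fused octalone | C1CCC(=O)[C@H]2[C@](C)(CC/C(C)=C/C(=O)OC(C)(C)C)[C@@H](C)C(O[Si](C(C)C)(C(C)C)C(C)C)=C[C@@]12C
F2 | step 15 | tert-butyl 7β-hydroxy-cis-cleroda-1,13E-dien-15-oate | C1CC=C[C@@H]2[C@@](C)(CC/C(C)=C/C(=O)OC(C)(C)C)[C@H](C)[C@@H](O)C[C@]12C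
F3 | step 19 | tert-butyl 7β-acetoxy-2-hydroxy-3-oxo-cis-cleroda-13E-en-15-oate (C2 epimers) | C1C(=O)C(O)C[C@@H]2[C@@](C)(CC/C(C)=C/C(=O)OC(C)(C)C)[C@H](C)[C@@H](OC(C)=O)C[C@]12C
F4 | step 19 | 2-O-triethylsilyl ether of F3 | C1C(=O)C(O[Si](CC)(CC)CC)C[C@@H]2[C@@](C)(CC/C(C)=C/C(=O)OC(C)(C)C)[C@H](C)[C@@H](OC(C)=O)C[C@]12C
F5 | step 19 | 18-(dimethylamino) Mannich base of F4 | CN(C)CC1C(=O)C(O[Si](CC)(CC)CC)C[C@@H]2[C@@](C)(CC/C(C)=C/C(=O)OC(C)(C)C)[C@H](C)[C@@H](OC(C)=O)C[C@]12C
F6 | step 19 | methiodide of F5 | C[N+](C)(C)CC1C(=O)C(O[Si](CC)(CC)CC)C[C@@H]2[C@@](C)(CC/C(C)=C/C(=O)OC(C)(C)C)[C@H](C)[C@@H](OC(C)=O)C[C@]12C.[I-]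
F7 | step 19 | tert-butyl 7β-acetoxy-3-oxo-2-(triethylsilyloxy)-cis-cleroda-4(18),13E-dien-15-oate | C=C1C(=O)C(O[Si](CC)(CC)CC)C[C@@H]2[C@@](C)(CC/C(C)=C/C(=O)OC(C)(C)C)[C@H](C)[C@@H](OC(C)=O)C[C@]12C
F8 | step 19 | 7β-acetoxy-2-hydroxy-3-oxo-cis-cleroda-4(18),13E-dien-15-oic acid (saturated C1–C2 ketol) | C=C1C(=O)C(O)C[C@@H]2[C@@](C)(CC/C(C)=C/C(=O)O)[C@H](C)[C@@H](OC(C)=O)C[C@]12C
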